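**Retrosynthetic overview**
1. C3–C1' (ring A to side chain): Suzuki–Miyaura coupling of a 3-chloro bicycle with a (1E,3E,5S)-dienylboronate. The boronate comes from (S)-2-methylbutan-1-ol by oxidation, Wittig olefination and boron–Wittig olefination.
2. C4a–C5 and C7–C7a (ring A to ring B): one-flask formal (3+2) annulation. 5-Bromo-2-chloro-4-iodopyridine serves as a 1,2-dianion equivalent of ring A, and dimethyl (S)-2-methoxy-2-methyl-3-oxobutanedioate is the complete C5–C6–C7 unit with CO2Me, OMe and CH3 in place.
3. Enabling feature: the cyclopentanone ring B (C4a, C5, C6, C7, C7a) is joined to the pyridine ring A only through the adjacent carbons C4a and C7a. Its two atoms bonded to ring A, carbinol C5 and ketone C7, are both carbonyl-derived and stand 1,3 across the quaternary, hydrogen-free C6, so a keto ester ketone and an ester can accept two aryl carbanions released in the order iodine, then bromine.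
4. C6 comes from (R)-lactic acid through a temporary tert-butyl dioxolanone ring (self-regeneration of the stereocentre, ring removed in step 3). C5 is relayed from C6 by chelation during the annulation.
5. Ring order: ring A is bought and ring B is closed in the key step. No other ring remains in the target.

Key step: step 8

Remark: the SMILES is read as methyl (5R,6S)-3-[(1E,3E,5S)-3,5-dimethylhepta-1,3-dien-1-yl]-5-hydroxy-6-methoxy-6-methyl-7-oxo-6,7-dihydro-5H-cyclopenta[c]pyridine-5-carboxylate, with OH at C5 and CH3 at C6 on the same face of ring B; atom numbers below follow this name.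

Step 1
Reactants: 1 (R)-lactic acid; 2 pivalaldehyde
Product: 3 (2R,5R)-2-tert-butyl-5-methyl-1,3-dioxolan-4-one (tert-butyl and methyl cis)
Conditions: p-TsOH·H2O (cat.), H2SO4 (cat.), pentane, reflux, Dean–Stark trap; crystallisation from pentane/Et2O at −78 °C
Reagents that add atoms: none
Why: Acid-catalysed acetalisation leaves the lactic acid centre untouched and should form the new acetal centre C2 mainly cis to the methyl group, the pure cis isomer being secured by low-temperature crystallisation.

Step 2
Reactants: 3 (2R,5R)-2-tert-butyl-5-methyl-1,3-dioxolan-4-one; 4 methyl chlorooxoacetate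
Product: 6 methyl 2-[(2R,4S)-2-tert-butyl-4-methyl-5-oxo-1,3-dioxolan-4-yl]-2-oxoacetate, via lithium enolate 5 (not isolated)
Conditions: lithium diisopropylamide (1.05 equiv), THF, −78 °C; cannulated into 4 (1.5 equiv), THF, −78 °C; AcOH quench at −78 °C
Reagents that add atoms: none
Why: Claisen-type C-acylation of an ester enolate with an acid chloride, in which the tert-butyl group shields one face of the planar enolate so that the oxalyl group enters trans to it and replaces the former hydrogen with retention, setting the quaternary centre that becomes C6.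

Step 3
Reactants: 6 methyl 2-[(2R,4S)-2-tert-butyl-4-methyl-5-oxo-1,3-dioxolan-4-yl]-2-oxoacetate
Product: 7 dimethyl (S)-2-hydroxy-2-methyl-3-oxobutanedioate
Conditions: HCl (1.25 M in MeOH), 45 °C; toluene azeotrope to strip the hemiketal
Reagents that add atoms: methanol, CO
Why: Acid-catalysed methanolysis (transesterification) of the acylal carbonyl opens the temporary ring and releases the aldehyde, the hydrogen-free quaternary centre is not involved, and acid is chosen over base to give retro-Claisen cleavage and α-ketol shift no trigger.

Step 4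
Reactants: 7 dimethyl (S)-2-hydroxy-2-methyl-3-oxobutanedioate
Product: 8 dimethyl (S)-2-methoxy-2-methyl-3-oxobutanedioate
Conditions: MeOTf (3 equiv), 2,6-di-tert-butyl-4-methylpyridine (3.5 equiv), CH2Cl2, 40 °C
Reagents that add atoms: methyl trifluoromethanesulfonate, COS(=O)(=O)C(F)(F)F
Why: O-alkylation of a hindered tertiary alcohol with methyl triflate and a non-nucleophilic pyridine base proceeds without a free alkoxide, so the α-ketol unit should neither rearrange nor fragment and the stereocentre is not touched.

Step 5
Reactants: 9 (S)-2-methylbutan-1-ol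
Product: 10 (S)-2-methylbutanal (kept as a dried CH2Cl2 solution)
Conditions: TEMPO (1 mol %), KBr (10 mol %), aq NaOCl (1.1 equiv), NaHCO3 buffer, CH2Cl2/H2O, 0 °C
Reagents that add atoms: none
Why: The Anelli oxidation (oxoammonium-mediated) stops at the aldehyde and is fast at 0 °C in a buffered two-phase medium, so the α-stereocentre should be preserved.

Step 6
Reactants: 10 (S)-2-methylbutanal; 11 2-(triphenylphosphoranylidene)propanal
Product: 12 (2E,4S)-2,4-dimethylhex-2-enal
Conditions: toluene, 80 °C
Reagents that add atoms: none
Why: Wittig olefination with a stabilised formyl ylide should give the (E)-trisubstituted enal, and the neutral medium leaves the stereocentre alone.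

Step 7
Reactants: 12 (2E,4S)-2,4-dimethylhex-2-enal; 13 bis[(pinacolato)boryl]methane
Product: 15 2-[(1E,3E,5S)-3,5-dimethylhepta-1,3-dien-1-yl]-4,4,5,5-tetramethyl-1,3,2-dioxaborolane, via lithiated diborylmethane 14 (not isolated)
Conditions: 13, lithium 2,2,6,6-tetramethylpiperidide (1.1 equiv), THF, 0 °C; 12, −78 °C to rt; water
Reagents that add atoms: none
Why: Boron–Wittig olefination, in which 1,2-addition of the stabilised gem-diboryl carbanion and syn boron–oxygen elimination should deliver the (E)-alkenylboronate without touching the existing (E)-alkene or the stereocentre.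

Step 8
Reactants: 16 5-bromo-2-chloro-4-iodopyridine; 8 dimethyl (S)-2-methoxy-2-methyl-3-oxobutanedioate
Product: 20 methyl (5R,6S)-3-chloro-5-hydroxy-6-methoxy-6-methyl-7-oxo-6,7-dihydro-5H-cyclopenta[c]pyridine-5-carboxylate, via pyridylmagnesium chloride 17 (not isolated), via magnesium alkoxide 18 (not isolated), via ring-metalated alkoxide 19 (not isolated)
Conditions: 16, iPrMgCl·LiCl (1.05 equiv), THF, −40 °C; 8 (0.95 equiv, azeotropically dried), −78 to −30 °C; iPrMgCl·LiCl (1.15 equiv), −30 to 0 °C; aq NH4Cl
Reagents that add atoms: none
Why: Iodine–magnesium exchange at pyridine C4 is far faster than bromine exchange and 17 does not eliminate to a pyridyne at −40 °C, so it should add cleanly to the ketone of 8, the most electrophilic and only non-ester carbonyl, giving alkoxide 18 and the C4a–C5 bond. The second charge of iPrMgCl·LiCl then exchanges the bromine next to the magnesium alkoxide, and the C7a carbanion of 19 attacks the ester on the quaternary carbon, expels methoxide and closes ring B by a 5-exo-trig acyl substitution that forms the C7–C7a bond, the other ester being safe because its attack would close a four-membered ring. The closest known reaction types are halogen–magnesium exchange followed by 1,2-addition to an α-keto ester and the Parham cyclisation of a metalated aryl halide onto a tethered ester, merged here into one formal (3+2) annulation of a 1,2-dianion equivalent with a 1,3-dielectrophile. C6 is brought in by 8 and cannot epimerise because it bears no hydrogen, and C5 is set from it by chelation control: magnesium held between the ketone oxygen and the methoxy oxygen sends the aryl group to the face flanked by CH3 rather than CO2Me, and magnesium held between the ketone and the ester carbonyl on C6 sends it to the face flanked by OCH3 rather than CH3, both chelates leading to the (5R,6S) isomer with OH cis to CH3. The step needs site selectivity on ring A, secured by the iodine-before-bromine order that puts the carbinol at C4a and the ketone at C7a while the carbon–chlorine bond stays inert, and chemoselectivity of the exchange reagent over two esters, secured by their fully substituted α-carbons and the low temperature.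

Step 9
Reactants: 20 methyl (5R,6S)-3-chloro-5-hydroxy-6-methoxy-6-methyl-7-oxo-6,7-dihydro-5H-cyclopenta[c]pyridine-5-carboxylate; 15 2-[(1E,3E,5S)-3,5-dimethylhepta-1,3-dien-1-yl]-4,4,5,5-tetramethyl-1,3,2-dioxaborolane
Product: 21 methyl (5R,6S)-3-[(1E,3E,5S)-3,5-dimethylhepta-1,3-dien-1-yl]-5-hydroxy-6-methoxy-6-methyl-7-oxo-6,7-dihydro-5H-cyclopenta[c]pyridine-5-carboxylate (target)
Conditions: Pd(OAc)2 (5 mol %), SPhos (10 mol %), K3PO4 (2 equiv), THF/H2O, 40 °C
Reagents that add atoms: none
Why: Suzuki–Miyaura coupling, in which the carbon–chlorine bond next to the ring nitrogen and para to the acyl-bearing carbon is activated for oxidative addition to zerovalent palladium, the dienyl group transfers with retention of both double-bond geometries, and the mild base and temperature are chosen to spare the tertiary aldol unit.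

**Compound list**
1 | (R)-lactic acid | C[C@@H](O)C(=O)O | starting material
2 | pivalaldehyde | CC(C)(C)C=O | starting material
3 | (2R,5R)-2-tert-butyl-5-methyl-1,3-dioxolan-4-one | C[C@H]1O[C@@H](C(C)(C)C)OC1=O | intermediate
4 | methyl chlorooxoacetate | COC(=O)C(=O)Cl | starting material
5 | lithium (2R)-2-tert-butyl-5-methyl-1,3-dioxol-4-olate (enolate of 3) | CC1=C(O[Li])O[C@H](C(C)(C)C)O1 | intermediate
6 | methyl 2-[(2R,4S)-2-tert-butyl-4-methyl-5-oxo-1,3-dioxolan-4-yl]-2-oxoacetate | C[C@@]1(C(=O)C(=O)OC)O[C@@H](C(C)(C)C)OC1=O | intermediate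
7 | dimethyl (S)-2-hydroxy-2-methyl-3-oxobutanedioate | COC(=O)[C@@](C)(O)C(=O)C(=O)OC | intermediate
8 | dimethyl (S)-2-methoxy-2-methyl-3-oxobutanedioate | COC(=O)[C@@](C)(OC)C(=O)C(=O)OC | intermediate
9 | (S)-2-methylbutan-1-ol | CC[C@H](C)CO | starting material
10 | (S)-2-methylbutanal | CC[C@H](C)C=O | intermediate
11 | 2-(triphenylphosphoranylidene)propanal | CC(C=O)=P(c1ccccc1)(c1ccccc1)c1ccccc1 | starting material
12 | (2E,4S)-2,4-dimethylhex-2-enal | CC[C@H](C)/C=C(C)/C=O | intermediate
13 | bis[(pinacolato)boryl]methane | CC1(C)OB(CB2OC(C)(C)C(C)(C)O2)OC1(C)C | starting material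
14 | lithio-bis[(pinacolato)boryl]methane | [Li]C(B1OC(C)(C)C(C)(C)O1)B1OC(C)(C)C(C)(C)O1 | intermediate
15 | 2-[(1E,3E,5S)-3,5-dimethylhepta-1,3-dien-1-yl]-4,4,5,5-tetramethyl-1,3,2-dioxaborolane | CC[C@H](C)/C=C(C)/C=C/B1OC(C)(C)C(C)(C)O1 | intermediate
16 | 5-bromo-2-chloro-4-iodopyridine | Clc1cc(I)c(Br)cn1 | starting material
17 | (5-bromo-2-chloropyridin-4-yl)magnesium chloride | Clc1cc([Mg]Cl)c(Br)cn1 | intermediate
18 | chloromagnesium alkoxide of dimethyl (2R,3S)-2-(5-bromo-2-chloropyridin-4-yl)-2-hydroxy-3-methoxy-3-methylbutanedioate | COC(=O)[C@@](C)(OC)[C@@](O[Mg]Cl)(C(=O)OC)c1cc(Cl)ncc1Br | intermediate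
19 | the same (2R,3S) alkoxide with chloromagnesium in place of bromine at pyridine C5 | COC(=O)[C@@](C)(OC)[C@@](O[Mg]Cl)(C(=O)OC)c1cc(Cl)ncc1[Mg]Cl | intermediate
20 | methyl (5R,6S)-3-chloro-5-hydroxy-6-methoxy-6-methyl-7-oxo-6,7-dihydro-5H-cyclopenta[c]pyridine-5-carboxylate | Clc1cc2c(cn1)C(=O)[C@@](C)(OC)[C@@]2(O)C(=O)OC | intermediate
21 | methyl (5R,6S)-3-[(1E,3E,5S)-3,5-dimethylhepta-1,3-dien-1-yl]-5-hydroxy-6-methoxy-6-methyl-7-oxo-6,7-dihydro-5H-cyclopenta[c]pyridine-5-carboxylate | CC[C@H](C)/C=C(C)/C=C/c1cc2c(cn1)C(=O)[C@@](C)(OC)[C@@]2(O)C(=O)OC | target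

**Step count and risks**

Total steps: 9. Longest linear sequence: 6 (steps 1, 2, 3, 4, 8, 9).

Steps most likely to fail:

Step 8. Three processes threaten it. Facial selectivity in the ketone addition may be poor if magnesium binds the two oxalyl carbonyls instead of the C6 donors. The magnesium alkoxide may fragment by retro-aldol cleavage on warming. The second charge of exchange reagent may attack an ester before the bromine is exchanged.

The fallback sets out from 16 and 8 and returns at 20, and it separates the two bond formations.
- 16 is exchanged with iPrMgCl·LiCl at −40 °C and added to 8 that has been precomplexed with MgBr2·OEt2.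
- The mixture is quenched cold and dimethyl (2R,3S)-2-(5-bromo-2-chloropyridin-4-yl)-2-hydroxy-3-methoxy-3-methylbutanedioate F1 is freed from its epimer by chromatography.
- Silylation (TMSOTf, 2,6-lutidine, CH2Cl2) removes the alkoxide as a source of fragmentation and should give dimethyl (2R,3S)-2-(5-bromo-2-chloropyridin-4-yl)-3-methoxy-3-methyl-2-[(trimethylsilyl)oxy]butanedioate F2.
- A classical Parham cyclisation by bromine–lithium exchange (nBuLi, THF/Et2O, −100 °C) closes ring B to methyl (5R,6S)-3-chloro-6-methoxy-6-methyl-7-oxo-5-[(trimethylsilyl)oxy]-6,7-dihydro-5H-cyclopenta[c]pyridine-5-carboxylate F3.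
- HF·pyridine in THF returns 20.

Step 4. Alkylation of the hindered, electron-poor tertiary hydroxyl group may be sluggish, which gives α-ketol rearrangement or decomposition of the keto ester time to compete.

The fallback sets out from 7 and returns at 8, and it builds the O–CH3 group in two non-basic stages.
- Dimethyl sulfide and dibenzoyl peroxide in MeCN at 0 °C (Pummerer-type thionium transfer, known for tertiary alcohols) should give dimethyl (S)-2-methyl-2-[(methylsulfanyl)methoxy]-3-oxobutanedioate F4.
- Desulfurisation with acetone-deactivated Raney nickel (Ni) in acetone/EtOH at rt cleaves both carbon–sulfur bonds and leaves the methyl ether 8 without reducing the ketone.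

Step 9. Base may deprotonate the C5 hydroxyl group. Retro-aldol opening and reclosure of ring B would then erode the configuration at C5 and C6. Protodeboronation of the dienylboronate may also compete.

The fallback sets out from 12 and 20 and returns at 21, using base-free tin chemistry.
- Takai-type olefination of 12 with Bu3SnCHBr2, CrCl2 and lithium iodide in THF/DMF should give tributyl[(1E,3E,5S)-3,5-dimethylhepta-1,3-dien-1-yl]stannane F5.
- F5 is joined to 20 by Stille coupling (Pd(PPh3)4, toluene, 90 °C) under neutral conditions to give 21.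

**Further compounds**
F1 | step 8 | dimethyl (2R,3S)-2-(5-bromo-2-chloropyridin-4-yl)-2-hydroxy-3-methoxy-3-methylbutanedioate | COC(=O)[C@@](C)(OC)[C@@](O)(C(=O)OC)c1cc(Cl)ncc1Br
F2 | step 8 | dimethyl (2R,3S)-2-(5-bromo-2-chloropyridin-4-yl)-3-methoxy-3-methyl-2-[(trimethylsilyl)oxy]butanedioate | COC(=O)[C@@](C)(OC)[C@@](O[Si](C)(C)C)(C(=O)OC)c1cc(Cl)ncc1Br
F3 | step 8 | methyl (5R,6S)-3-chloro-6-methoxy-6-methyl-7-oxo-5-[(trimethylsilyl)oxy]-6,7-dihydro-5H-cyclopenta[c]pyridine-5-carboxylate | Clc1cc2c(cn1)C(=O)[C@@](C)(OC)[C@@]2(O[Si](C)(C)C)C(=O)OC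
F4 | step 4 | dimethyl (S)-2-methyl-2-[(methylsulfanyl)methoxy]-3-oxobutanedioate | COC(=O)[C@@](C)(OCSC)C(=O)C(=O)OC
F5 | step 9 | tributyl[(1E,3E,5S)-3,5-dimethylhepta-1,3-dien-1-yl]stannane | CC[C@H](C)/C=C(C)/C=C/[Sn](CCCC)(CCCC)CCCC
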